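**Retrosynthetic overview**

1. Ring A is the quinone carrying the 2-(2-methoxyphenyl)ethyl chain, numbered C1(=O), C2(OH), C3(Me), C4(=O), C5(ring B), C6(chain). It is cut at C1–C2 and C4–C5 into cyclopropenone 15 (C1, C6, C5) and the β-lithiated β-methoxymethacrylamide 20 (C2, C3, C4), which are joined by an anionic [3+3] annulation.
2. Enabling feature: the six carbons of ring A are two head-to-tail O=C–C=C triads (C1/C6/C5 and C4/C3/C2). A cyclopropenone is a strained, masked acyl cation plus cis-vinyl anion, and a β-metallated acrylamide is the complementary vinyl anion plus acyl cation. The C2 oxygen (carried as OMe) directs the lithiation, and the ortho-OMe of ring B steers the C1–C5 cleavage.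
3. Ring B travels as a 1,2,4-trimethoxy-3-methylbenzene and is oxidised to its methoxyquinone with (NH4)2Ce(NO3)6 after the annulation. Its bromide 7 comes from 1,2,4-trimethoxybenzene by lithiation/methylation, bromination and acylation/reduction.
4. Cyclopropenone 15 comes from Sonogashira coupling of 7 with butyne 12, then difluorocarbene addition and hydrolysis.
5. Ring order: benzene ring B (bought) → cyclopropenone ring (step 8) → quinone ring A (step 10) → quinone ring B by oxidation (step 11). Both vinylogous methyl esters are hydrolysed last (step 12).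

Key step: step 10

Remark: the target SMILES carries no stereodescriptor, so the hindered axis between the two quinone rings is taken as unspecified and is formed without control.

**Route**

Step 1
Reactants: 1 1,2,4-trimethoxybenzene
Product: 3 1,2,4-trimethoxy-3-methylbenzene, via 3-lithio-1,2,4-trimethoxybenzene 2 (not isolated)
Conditions: n-BuLi, TMEDA, THF, 0 °C; MeI, −78 °C to rt
Reagents that add atoms: iodomethane, CI
Why: Directed ortho-metalation, in which the C3–H between two methoxy groups is the most acidic ring proton and the aryllithium is methylated by SN2 on MeI.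

Step 2
Reactants: 3 1,2,4-trimethoxy-3-methylbenzene
Product: 4 1-bromo-2,4,5-trimethoxy-3-methylbenzene
Conditions: NBS, MeCN, 0 °C to rt
Reagents that add atoms: N-bromosuccinimide, O=C1CCC(=O)N1Br
Why: Electrophilic aromatic bromination should go to the free position that is para to one methoxy group and ortho to another, the site also attacked in 1,2,4-trimethoxybenzene itself.

Step 3
Reactants: 4 1-bromo-2,4,5-trimethoxy-3-methylbenzene; 5 phenylacetyl chloride
Product: 6 1-(2-bromo-3,5,6-trimethoxy-4-methylphenyl)-2-phenylethan-1-one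
Conditions: TiCl4, CH2Cl2, −20 to 0 °C
Reagents that add atoms: none
Why: Friedel–Crafts acylation at the only remaining ring position, activated by the ortho-methoxy and para-methyl groups, with TiCl4 chosen over AlCl3 to limit ether cleavage.

Step 4
Reactants: 6 1-(2-bromo-3,5,6-trimethoxy-4-methylphenyl)-2-phenylethan-1-one
Product: 7 1-bromo-2,4,5-trimethoxy-3-methyl-6-(2-phenylethyl)benzene
Conditions: Et3SiH, TFA, rt to 50 °C
Reagents that add atoms: none
Why: Ionic hydrogenation of an electron-rich aryl ketone to the methylene compound (via the benzylic cation or the derived stilbene) leaves the aryl bromide and the ethers untouched.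

Step 5
Reactants: 8 1-(chloromethyl)-2-methoxybenzene; 9 trimethyl(prop-1-yn-1-yl)silane
Product: 11 [4-(2-methoxyphenyl)but-1-yn-1-yl]trimethylsilane, via lithiated silylpropyne 10 (not isolated)
Conditions: 9, n-BuLi, THF, −78 °C; then 8, −78 °C to rt
Reagents that add atoms: none
Why: Propargylic lithiation of the silylpropyne and SN2 alkylation by the benzylic chloride, with the silyl group suppressing allene formation.

Step 6
Reactants: 11 [4-(2-methoxyphenyl)but-1-yn-1-yl]trimethylsilane
Product: 12 1-(but-3-yn-1-yl)-2-methoxybenzene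
Conditions: K2CO3 (cat.), MeOH, rt
Reagents that add atoms: none
Why: Base-catalysed protodesilylation of an alkynylsilane by methanolysis.

Step 7
Reactants: 7 1-bromo-2,4,5-trimethoxy-3-methyl-6-(2-phenylethyl)benzene; 12 1-(but-3-yn-1-yl)-2-methoxybenzene
Product: 13 1-[4-(2-methoxyphenyl)but-1-yn-1-yl]-2,4,5-trimethoxy-3-methyl-6-(2-phenylethyl)benzene
Conditions: PdCl2(MeCN)2 (cat.), XPhos (cat.), Cs2CO3, MeCN, 80 °C
Reagents that add atoms: none
Why: Copper-free Sonogashira coupling, in which the bulky electron-rich biarylphosphine allows oxidative addition of the hindered electron-rich aryl bromide to zerovalent palladium and the absence of copper suppresses diyne formation.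

Step 8
Reactants: 13 1-[4-(2-methoxyphenyl)but-1-yn-1-yl]-2,4,5-trimethoxy-3-methyl-6-(2-phenylethyl)benzene
Product: 15 2-[2-(2-methoxyphenyl)ethyl]-3-[2,4,5-trimethoxy-3-methyl-6-(2-phenylethyl)phenyl]cycloprop-2-en-1-one, via gem-difluorocyclopropene 14 (not isolated)
Conditions: TMSCF3, NaI (cat.), THF, 70 °C (sealed); then wet SiO2, rt
Reagents that add atoms: (trifluoromethyl)trimethylsilane, C[Si](C)(C)C(F)(F)F; water, O
Why: [2+1] cycloaddition of difluorocarbene to the internal alkyne gives the 3,3-difluorocyclopropene, which ionises to the aryl-stabilised fluorocyclopropenium ion and hydrolyses on wet silica to the cyclopropenone.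

Step 9
Reactants: 16 N,N-diethylpropanamide
Product: 19 (E)-N,N-diethyl-3-methoxy-2-methylprop-2-enamide, via amide enolate 17 (not isolated), via formyl amide enolate 18 (not isolated)
Conditions: LDA, THF, −78 °C; HCO2Me, −78 to 0 °C; Me2SO4, DMPU, 0 °C to rt
Reagents that add atoms: methyl formate, COC=O; dimethyl sulfate, COS(=O)(=O)OC
Why: Crossed Claisen formylation of the amide enolate followed by O-methylation of the hydroxymethylene enolate with a hard electrophile in a dipolar medium (as in β-methoxyacrylate syntheses) should give mainly the E isomer, methoxy trans to the carbonyl, with any Z isomer removed by chromatography.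

Step 10
Reactants: 19 (E)-N,N-diethyl-3-methoxy-2-methylprop-2-enamide; 15 2-[2-(2-methoxyphenyl)ethyl]-3-[2,4,5-trimethoxy-3-methyl-6-(2-phenylethyl)phenyl]cycloprop-2-en-1-one
Product: 24 2-methoxy-6-[2-(2-methoxyphenyl)ethyl]-3-methyl-5-[2,4,5-trimethoxy-3-methyl-6-(2-phenylethyl)phenyl]cyclohexa-2,5-diene-1,4-dione, via vinyllithium 20 (not isolated), via lithium cyclopropenolate 21 (not isolated), via ring-opened vinyllithium 22 (not isolated), via tetrahedral aminal alkoxide 23 (not isolated)
Conditions: 19, s-BuLi, TMEDA, THF, −95 °C; then 15, −95 to −78 °C; then HMPA, −78 to −20 °C; 1 M HCl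
Reagents that add atoms: none
Why: Proposed new method: the chelated vinyllithium 20 should add 1,2 to the exposed carbonyl of 15 to give cyclopropenolate 21, whose strained C(O)–C(aryl) bond then cleaves (HMPA frees the alkoxide) to the cis-β-acylvinyllithium 22, which closes onto the diethylamide to give the tetrahedral adduct 23 that collapses to the quinone only on acidic work-up, so that C1–C2 and C4–C5 of ring A arise in one flask and the quinone never meets an organolithium. The closest known reaction types are the β-lithiation of β-alkoxyacrylates with addition to ketones (tetronate synthesis), the 1,2-addition of organolithiums to cyclopropenones, the nucleophile-induced C–C cleavage of cyclopropenones to cis-acrylic acid derivatives and the Parham-type cyclisation of organolithiums onto tertiary amides; their merger into a [3+3] quinone annulation is what is new. Ring A closes by a 6-exo-trig acyl addition, made geometrically easy because acyl group and carbanion are cis on the former cyclopropene double bond and ketone and amide are cis on the acrylamide double bond, while the alternative 4-exo or 5-endo conjugate closures are disfavoured. No lasting stereocentre is formed (21 and 23 are racemic intermediates and the aryl–quinone axis is not controlled). The step needs 1,2- over 1,4-addition (hard chelated vinyllithium at −95 °C, with enolisation disfavoured because it would destroy the cyclopropenium-oxide character), cleavage toward the aryl-bearing ring carbon (the in-plane carbanion is stabilised inductively by the sp2 aryl carbon, by overlap with the π-system of the twisted di-ortho-substituted ring and by chelation of lithium to its ortho-methoxy oxygen) and C- over O-acylation (the amide, unlike an ester, is not attacked by the tertiary alkoxide, which blocks spiro-tetronate formation).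

Step 11
Reactants: 24 2-methoxy-6-[2-(2-methoxyphenyl)ethyl]-3-methyl-5-[2,4,5-trimethoxy-3-methyl-6-(2-phenylethyl)phenyl]cyclohexa-2,5-diene-1,4-dione
Product: 25 2-methoxy-5-[4-methoxy-5-methyl-3,6-dioxo-2-(2-phenylethyl)cyclohexa-1,4-dien-1-yl]-6-[2-(2-methoxyphenyl)ethyl]-3-methylcyclohexa-2,5-diene-1,4-dione
Conditions: (NH4)2Ce(NO3)6, MeCN/H2O, 0 °C
Reagents that add atoms: water, O
Why: Oxidative demethylation of the para-dimethoxy pair of the hexasubstituted, most electron-rich ring by tetravalent cerium, while the anisole ring and the existing quinone are much harder to oxidise.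

Step 12
Reactants: 25 2-methoxy-5-[4-methoxy-5-methyl-3,6-dioxo-2-(2-phenylethyl)cyclohexa-1,4-dien-1-yl]-6-[2-(2-methoxyphenyl)ethyl]-3-methylcyclohexa-2,5-diene-1,4-dione
Product: 26 2-hydroxy-5-[4-hydroxy-5-methyl-3,6-dioxo-2-(2-phenylethyl)cyclohexa-1,4-dien-1-yl]-6-[2-(2-methoxyphenyl)ethyl]-3-methylcyclohexa-2,5-diene-1,4-dione (CNP0202346.0)
Conditions: 1 M NaOH, THF/H2O, argon, 0 °C to rt; then 1 M HCl
Reagents that add atoms: sodium hydroxide, [Na+].[OH-]
Why: Vinylogous ester saponification by addition–elimination of hydroxide at the two methoxy-bearing quinone carbons, with the aryl methyl ether inert and no other site for irreversible addition on the fully substituted rings.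

**Compound list**

1 | 1,2,4-trimethoxybenzene | COc1ccc(OC)c(OC)c1 | starting material
2 | 3-lithio-1,2,4-trimethoxybenzene | COc1ccc(OC)c([Li])c1OC | intermediate (not isolated)
3 | 1,2,4-trimethoxy-3-methylbenzene | COc1ccc(OC)c(C)c1OC | intermediate
4 | 1-bromo-2,4,5-trimethoxy-3-methylbenzene | COc1cc(Br)c(OC)c(C)c1OC | intermediate
5 | phenylacetyl chloride | O=C(Cl)Cc1ccccc1 | starting material
6 | 1-(2-bromo-3,5,6-trimethoxy-4-methylphenyl)-2-phenylethan-1-one | COc1c(C(=O)Cc2ccccc2)c(Br)c(OC)c(C)c1OC | intermediate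
7 | 1-bromo-2,4,5-trimethoxy-3-methyl-6-(2-phenylethyl)benzene | COc1c(CCc2ccccc2)c(Br)c(OC)c(C)c1OC | intermediate
8 | 1-(chloromethyl)-2-methoxybenzene | COc1ccccc1CCl | starting material
9 | trimethyl(prop-1-yn-1-yl)silane | CC#C[Si](C)(C)C | starting material
10 | (3-lithioprop-1-yn-1-yl)trimethylsilane | [Li]CC#C[Si](C)(C)C | intermediate (not isolated)
11 | [4-(2-methoxyphenyl)but-1-yn-1-yl]trimethylsilane | COc1ccccc1CCC#C[Si](C)(C)C | intermediate
12 | 1-(but-3-yn-1-yl)-2-methoxybenzene | COc1ccccc1CCC#C | intermediate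
13 | 1-[4-(2-methoxyphenyl)but-1-yn-1-yl]-2,4,5-trimethoxy-3-methyl-6-(2-phenylethyl)benzene | COc1ccccc1CCC#Cc1c(OC)c(C)c(OC)c(OC)c1CCc1ccccc1 | intermediate
14 | 1-{3,3-difluoro-2-[2-(2-methoxyphenyl)ethyl]cycloprop-1-en-1-yl}-2,4,5-trimethoxy-3-methyl-6-(2-phenylethyl)benzene | FC1(F)C(CCc2ccccc2OC)=C1c1c(OC)c(C)c(OC)c(OC)c1CCc1ccccc1 | intermediate (not isolated)
15 | 2-[2-(2-methoxyphenyl)ethyl]-3-[2,4,5-trimethoxy-3-methyl-6-(2-phenylethyl)phenyl]cycloprop-2-en-1-one | O=C1C(CCc2ccccc2OC)=C1c1c(OC)c(C)c(OC)c(OC)c1CCc1ccccc1 | intermediate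
16 | N,N-diethylpropanamide | CCC(=O)N(CC)CC | starting material
17 | lithium (Z)-enolate of N,N-diethylpropanamide | C/C=C(\O[Li])N(CC)CC | intermediate (not isolated)
18 | lithium enolate of N,N-diethyl-2-methyl-3-oxopropanamide (double-bond geometry mobile) | [Li]OC=C(C)C(=O)N(CC)CC | intermediate (not isolated)
19 | (E)-N,N-diethyl-3-methoxy-2-methylprop-2-enamide | CO/C=C(\C)C(=O)N(CC)CC | intermediate
20 | N,N-diethyl-3-lithio-3-methoxy-2-methylprop-2-enamide, lithium cis to the amide carbonyl | CO/C([Li])=C(\C)C(=O)N(CC)CC | intermediate (not isolated)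
21 | lithium cyclopropenolate, the 1,2-adduct of 20 to the carbonyl of 15 (racemic) | CO/C(C1(O[Li])C(CCc2ccccc2OC)=C1c1c(OC)c(C)c(OC)c(OC)c1CCc1ccccc1)=C(\C)C(=O)N(CC)CC | intermediate (not isolated)
22 | ring-opened β-acylvinyllithium, lithium cis to the ketone, ketone cis to the amide | CO/C(C(=O)/C(CCc1ccccc1OC)=C(\[Li])c1c(OC)c(C)c(OC)c(OC)c1CCc1ccccc1)=C(\C)C(=O)N(CC)CC | intermediate (not isolated)
23 | lithium 1-(diethylamino)-3-methoxy-2-methyl-4-oxocyclohexa-2,5-dien-1-olate carrying the aryl group at C6 and the arylethyl chain at C5 (racemic) | COC1=C(C)C(O[Li])(N(CC)CC)C(c2c(OC)c(C)c(OC)c(OC)c2CCc2ccccc2)=C(CCc2ccccc2OC)C1=O | intermediate (not isolated)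
24 | 2-methoxy-6-[2-(2-methoxyphenyl)ethyl]-3-methyl-5-[2,4,5-trimethoxy-3-methyl-6-(2-phenylethyl)phenyl]cyclohexa-2,5-diene-1,4-dione | COc1ccccc1CCC1=C(c2c(CCc3ccccc3)c(OC)c(OC)c(C)c2OC)C(=O)C(C)=C(OC)C1=O | intermediate
25 | 2-methoxy-5-[4-methoxy-5-methyl-3,6-dioxo-2-(2-phenylethyl)cyclohexa-1,4-dien-1-yl]-6-[2-(2-methoxyphenyl)ethyl]-3-methylcyclohexa-2,5-diene-1,4-dione | COc1ccccc1CCC1=C(C2=C(CCc3ccccc3)C(=O)C(OC)=C(C)C2=O)C(=O)C(C)=C(OC)C1=O | intermediate
26 | 2-hydroxy-5-[4-hydroxy-5-methyl-3,6-dioxo-2-(2-phenylethyl)cyclohexa-1,4-dien-1-yl]-6-[2-(2-methoxyphenyl)ethyl]-3-methylcyclohexa-2,5-diene-1,4-dione | COc1ccccc1CCC1=C(C2=C(CCc3ccccc3)C(=O)C(O)=C(C)C2=O)C(=O)C(C)=C(O)C1=O | target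

**Step count and risks**

Total step count: 12. Longest linear sequence: 9 steps (1, 2, 3, 4, 7, 8, 10, 11, 12).

Steps most likely to fail:

1. Step 10 (proposed new method).
   - What may go wrong: the lithium cyclopropenolate may not fragment, or may fragment toward the alkyl-bearing ring carbon. Conjugate addition or deprotonation of the cyclopropenone may compete with 1,2-addition. The vinyl anion may be protonated before it closes onto the hindered amide.
   - Fallback (known chemistry, biaryl coupling in place of annulation): it sets out from bromides 4 and 7 and comes back to the route at 25.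
   - 4 would be acylated with (2-methoxyphenyl)acetyl chloride (TiCl4, CH2Cl2) to 1-(2-bromo-3,5,6-trimethoxy-4-methylphenyl)-2-(2-methoxyphenyl)ethan-1-one F1.
   - F1 would be reduced (Et3SiH, TFA) to 1-bromo-2,4,5-trimethoxy-6-[2-(2-methoxyphenyl)ethyl]-3-methylbenzene F2.
   - F2 would be converted by bromine–lithium exchange (n-BuLi, THF, −78 °C) into {2,4,5-trimethoxy-6-[2-(2-methoxyphenyl)ethyl]-3-methylphenyl}lithium F3, which would be quenched with 2-isopropoxy-4,4,5,5-tetramethyl-1,3,2-dioxaborolane to the pinacol boronate 2-{2,4,5-trimethoxy-6-[2-(2-methoxyphenyl)ethyl]-3-methylphenyl}-4,4,5,5-tetramethyl-1,3,2-dioxaborolane F4.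
   - Suzuki–Miyaura coupling of F4 with 7 (Pd(OAc)2, SPhos, K3PO4, toluene/H2O, 100 °C) would give 2,2',4,4',5,5'-hexamethoxy-6-[2-(2-methoxyphenyl)ethyl]-3,3'-dimethyl-6'-(2-phenylethyl)-1,1'-biphenyl F5.
   - Excess (NH4)2Ce(NO3)6 in MeCN/H2O would oxidise both rings of F5 to 25.

2. Step 3.
   - What may go wrong: ipso attack at the brominated carbon with migration or loss of bromine, and Lewis-acid cleavage of the methoxy group ortho to the new ketone.
   - Fallback (cross-coupling in place of acylation/reduction): it sets out from 4 and comes back at 7, bypassing 6.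
   - 4 would be iodinated at its last free position (N-iodosuccinimide, cat. TFA, MeCN) to 1-bromo-2-iodo-3,4,6-trimethoxy-5-methylbenzene F6.
   - An iodide-selective B-alkyl Suzuki–Miyaura coupling (Pd(dppf)Cl2, K3PO4, THF/H2O, 60 °C) of F6 with 9-(2-phenylethyl)-9-borabicyclo[3.3.1]nonane F7, made in the flask from styrene and 9-borabicyclo[3.3.1]nonane, would give 7 directly.

3. Step 7.
   - What may go wrong: slow oxidative addition into the di-ortho-substituted, electron-rich C–Br bond, during which the terminal alkyne oligomerises.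
   - Fallback (reversed polarity of the coupling): it sets out from 12 and 7 and comes back at 13.
   - 12 would be iodinated (N-iodosuccinimide, cat. AgNO3, acetone) to 1-(4-iodobut-3-yn-1-yl)-2-methoxybenzene F8.
   - 7 would be converted (n-BuLi, THF, −78 °C) into [2,4,5-trimethoxy-3-methyl-6-(2-phenylethyl)phenyl]lithium F9 and then with ZnCl2 into chlorido[2,4,5-trimethoxy-3-methyl-6-(2-phenylethyl)phenyl]zinc F10.
   - Negishi coupling of F10 with F8 (Pd(PPh3)4, THF, rt) would give 13.

**Further compounds**

F1 | step 10 | 1-(2-bromo-3,5,6-trimethoxy-4-methylphenyl)-2-(2-methoxyphenyl)ethan-1-one | COc1ccccc1CC(=O)c1c(Br)c(OC)c(C)c(OC)c1OC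
F2 | step 10 | 1-bromo-2,4,5-trimethoxy-6-[2-(2-methoxyphenyl)ethyl]-3-methylbenzene | COc1ccccc1CCc1c(Br)c(OC)c(C)c(OC)c1OC
F3 | step 10 | {2,4,5-trimethoxy-6-[2-(2-methoxyphenyl)ethyl]-3-methylphenyl}lithium | COc1ccccc1CCc1c([Li])c(OC)c(C)c(OC)c1OC
F4 | step 10 | 2-{2,4,5-trimethoxy-6-[2-(2-methoxyphenyl)ethyl]-3-methylphenyl}-4,4,5,5-tetramethyl-1,3,2-dioxaborolane | COc1ccccc1CCc1c(B2OC(C)(C)C(C)(C)O2)c(OC)c(C)c(OC)c1OC
F5 | step 10 | 2,2',4,4',5,5'-hexamethoxy-6-[2-(2-methoxyphenyl)ethyl]-3,3'-dimethyl-6'-(2-phenylethyl)-1,1'-biphenyl | COc1ccccc1CCc1c(-c2c(OC)c(C)c(OC)c(OC)c2CCc2ccccc2)c(OC)c(C)c(OC)c1OC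
F6 | step 3 | 1-bromo-2-iodo-3,4,6-trimethoxy-5-methylbenzene | COc1c(I)c(Br)c(OC)c(C)c1OC
F7 | step 3 | 9-(2-phenylethyl)-9-borabicyclo[3.3.1]nonane | B1(CCc2ccccc2)C2CCCC1CCC2
F8 | step 7 | 1-(4-iodobut-3-yn-1-yl)-2-methoxybenzene | COc1ccccc1CCC#CI
F9 | step 7 | [2,4,5-trimethoxy-3-methyl-6-(2-phenylethyl)phenyl]lithium | COc1c(CCc2ccccc2)c([Li])c(OC)c(C)c1OC
F10 | step 7 | chlorido[2,4,5-trimethoxy-3-methyl-6-(2-phenylethyl)phenyl]zinc | COc1c(CCc2ccccc2)c([Zn]Cl)c(OC)c(C)c1OC
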